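Plan
- Retrosynthesis: the O8 methacrylate and then the O10 acetate together with H8 are removed (a Tishchenko-type relay from a C8 ketone and a free C10 carbinol); the ring bond C9–C10 is then cut as an aldol bond.
- Enabling feature: in the ring segment C8(O)–C9H2–C10(O)(CH3)–C1(=O), C10 is the acetyl carbonyl of a chelating C1/C10 1,2-diketone and C9 is the α-carbon of a C8 ketone on the butenolide ring (C6–C7–C11–C12–O). C9 is activated as a β-keto acid (extra CO2H, lost during ring closure) and C8 stays at the ketone level until after the closure.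
- The open-chain butenolide is cut at C8–C9 (acid plus malonate), at C6–C7 and O–C12 (Ni/Cr coupling of a Z-enal with a tetrasubstituted enol triflate, then lactonisation), at C1–C10 (dithiane acylation) and at C3–C4 (Negishi coupling).
- Forward order: C1–C6 chain with the Z alkene, then the butenolide ring, then the ten-membered carbocycle (C9–C10), then C8 reduction with acetyl transfer, then the methacrylate.
- Stereochemistry: 4Z from (2Z)-3-iodobut-2-en-1-ol with retention; C6 (R) from the chiral chromium ligand; C10 (S) from the chiral copper catalyst in the ring closure; C8 (S) relayed from C10 by intramolecular hydride delivery.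

Key step: step 13

Remark: positions are numbered as in germacranolides: C1 ring ketone, C2, C3, C4 (bears CH3 C15), C5, C6 (lactone CH–O), C7, C8 (CH–O), C9, C10 (bears CH3 C14), C11 (butenolide α-carbon), C12 (lactone C=O), C13 (CH2OAc).

Step 1
Reactants: 1 but-2-yn-1-ol
Product: 2 (2Z)-3-iodobut-2-en-1-ol
Conditions: NaAlH2(OCH2CH2OMe)2, THF, 0 → 23 °C; EtOAc; then I2, THF, −78 °C
Reagents that add atoms: iodine, II
Why: trans-hydroalumination of the propargylic alcohol through its alkoxyaluminate puts aluminium on the carbon that becomes C4, and iodinolysis with retention gives the Z-iodoalkene that fixes the 4Z geometry (hydroalumination–iodination of a 2-alkyn-1-ol).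

Step 2
Reactants: 2 (2Z)-3-iodobut-2-en-1-ol; 3 (3-ethoxy-3-oxopropyl)zinc bromide (2.5 equiv)
Product: 4 ethyl (4Z)-6-hydroxy-4-methylhex-4-enoate
Conditions: Pd(PPh3)4 (5 mol %), THF, 23 → 50 °C
Reagents that add atoms: none
Why: Negishi sp2–sp3 cross-coupling on zerovalent palladium proceeds with retention of alkene geometry, so the propanoate chain (C3–C1) ends up cis to the CH2OH carbon (C6), the excess zinc reagent absorbing the free hydroxyl.

Step 3
Reactants: 4 ethyl (4Z)-6-hydroxy-4-methylhex-4-enoate; 5 2-methyl-1,3-dithiane (3 equiv)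
Product: 7 (4Z)-6-hydroxy-4-methyl-1-(2-methyl-1,3-dithian-2-yl)hex-4-en-1-one, via lithiated dithiane 6 (not isolated)
Conditions: n-BuLi, THF, −30 °C; then 4, −78 → 0 °C; aq. NH4Cl
Reagents that add atoms: none
Why: Corey–Seebach acylation, in which the tertiary dithianyl anion adds once to the ester and the hindered ketone resists a second addition, gives C1 as ketone and C10 as dithioketal, an acid-stable mask of the 1,2-diketone.

Step 4
Reactants: 7 (4Z)-6-hydroxy-4-methyl-1-(2-methyl-1,3-dithian-2-yl)hex-4-en-1-one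
Product: 8 (2Z)-3-methyl-6-(2-methyl-1,3-dithian-2-yl)-6-oxohex-2-enal
Conditions: MnO2, CH2Cl2, 23 °C
Reagents that add atoms: none
Why: MnO2 oxidises only the allylic alcohol under neutral conditions, which should leave the dithioketal, the ketone and the Z geometry untouched (allylic oxidation).

Step 5
Reactants: 9 methyl propanoate; 10 di-tert-butyl oxalate
Product: 11 1-tert-butyl 4-methyl 3-methyl-2-oxobutanedioate
Conditions: LiN(SiMe3)2 (2.1 equiv), THF, −78 °C; then 10, −78 → 0 °C; 1 M HCl
Reagents that add atoms: none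
Why: crossed Claisen condensation, in which the preformed ester enolate is acylated by the non-enolisable oxalate and the product is protected as its stabilised enolate until work-up.

Step 6
Reactants: 11 1-tert-butyl 4-methyl 3-methyl-2-oxobutanedioate
Product: 12 1-tert-butyl 4-methyl (2Z)-3-methyl-2-[(trifluoromethanesulfonyl)oxy]but-2-enedioate
Conditions: NaH, Et2O, 0 °C; then (CF3SO2)2O, −78 → 0 °C
Reagents that add atoms: triflic anhydride, O=S(=O)(OS(=O)(=O)C(F)(F)F)C(F)(F)F
Why: O-sulfonylation of the sodium chelate, in which sodium bridges the enolate oxygen and the methyl ester carbonyl, should give the enol triflate with OTf cis to CO2Me, the geometry needed for the later lactonisation (enol triflate formation from a β-keto ester).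

Step 7
Reactants: 12 1-tert-butyl 4-methyl (2Z)-3-methyl-2-[(trifluoromethanesulfonyl)oxy]but-2-enedioate
Product: 13 1-tert-butyl 4-methyl (2E)-3-(bromomethyl)-2-[(trifluoromethanesulfonyl)oxy]but-2-enedioate
Conditions: N-bromosuccinimide, AIBN (cat.), PhCF3, 80 °C
Reagents that add atoms: N-bromosuccinimide, O=C1CCC(=O)N1Br
Why: Wohl–Ziegler bromination, site-selective because the only allylic C–H bonds are those of the methyl group on the electron-poor tetrasubstituted alkene.

Step 8
Reactants: 13 1-tert-butyl 4-methyl (2E)-3-(bromomethyl)-2-[(trifluoromethanesulfonyl)oxy]but-2-enedioate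
Product: 14 1-tert-butyl 4-methyl (2Z)-3-(acetoxymethyl)-2-[(trifluoromethanesulfonyl)oxy]but-2-enedioate
Conditions: KOAc, 18-crown-6 (cat.), MeCN, 23 °C
Reagents that add atoms: potassium acetate, CC(=O)[O-].[K+]
Why: SN2 displacement of the primary allylic bromide by acetate installs the C13 acetate at a stage where no base-sensitive stereocentre exists.

Step 9
Reactants: 8 (2Z)-3-methyl-6-(2-methyl-1,3-dithian-2-yl)-6-oxohex-2-enal; 14 1-tert-butyl 4-methyl (2Z)-3-(acetoxymethyl)-2-[(trifluoromethanesulfonyl)oxy]but-2-enedioate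
Product: 16 tert-butyl (2R)-4-(acetoxymethyl)-2-[(1Z)-2-methyl-5-(2-methyl-1,3-dithian-2-yl)-5-oxopent-1-en-1-yl]-5-oxo-2,5-dihydrofuran-3-carboxylate, via silyl ether 15 (not isolated)
Conditions: CrCl2 (15 mol %), chiral oxazoline–sulfonamide ligand (17 mol %), NiCl2(2,9-dimethyl-1,10-phenanthroline) (2 mol %), Mn, Me3SiCl, LiCl, MeCN, 23 °C; then 1 M HCl, THF
Reagents that add atoms: none
Why: Nozaki–Hiyama–Kishi coupling, in which zerovalent nickel inserts into the enol triflate and the alkenyl group passes to trivalent chromium and adds 1,2 to the enal, the chromium ligand (enantiomer chosen to give 6R) controlling the face at C6, after which the freed C6 hydroxyl closes onto the cis methyl ester to give the butenolide.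

Step 10
Reactants: 16 tert-butyl (2R)-4-(acetoxymethyl)-2-[(1Z)-2-methyl-5-(2-methyl-1,3-dithian-2-yl)-5-oxopent-1-en-1-yl]-5-oxo-2,5-dihydrofuran-3-carboxylate
Product: 17 (2R)-4-(acetoxymethyl)-2-[(1Z)-2-methyl-5-(2-methyl-1,3-dithian-2-yl)-5-oxopent-1-en-1-yl]-5-oxo-2,5-dihydrofuran-3-carboxylic acid
Conditions: CF3CO2H/CH2Cl2 1:4, 0 °C
Reagents that add atoms: none
Why: acidolysis of the tert-butyl ester (loss of 2-methylpropene) frees the C8 acid, while the dithioketal, the acetate and the lactone should be stable to anhydrous acid at 0 °C.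

Step 11
Reactants: 17 (2R)-4-(acetoxymethyl)-2-[(1Z)-2-methyl-5-(2-methyl-1,3-dithian-2-yl)-5-oxopent-1-en-1-yl]-5-oxo-2,5-dihydrofuran-3-carboxylic acid
Product: 19 tert-butyl 3-{(2R)-4-(acetoxymethyl)-2-[(1Z)-2-methyl-5-(2-methyl-1,3-dithian-2-yl)-5-oxopent-1-en-1-yl]-5-oxo-2,5-dihydrofuran-3-yl}-3-oxopropanoate, via acyl imidazolide 18 (not isolated)
Conditions: 1,1'-carbonyldiimidazole, THF, 23 °C; then preformed Mg(O2CCH2CO2tBu)2, 23 → 40 °C; 0.5 M HCl
Reagents that add atoms: magnesium bis(3-tert-butoxy-3-oxopropanoate), CC(C)(C)OC(=O)CC(=O)[O-].CC(C)(C)OC(=O)CC(=O)[O-].[Mg+2]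
Why: Masamune–Brooks homologation, in which the acyl imidazolide C-acylates the magnesium malonate chelate under near-neutral conditions and CO2 is lost on work-up, adds C9 as a β-keto ester without exposing the butenolide C6–H to a strong base.

Step 12
Reactants: 19 tert-butyl 3-{(2R)-4-(acetoxymethyl)-2-[(1Z)-2-methyl-5-(2-methyl-1,3-dithian-2-yl)-5-oxopent-1-en-1-yl]-5-oxo-2,5-dihydrofuran-3-yl}-3-oxopropanoate
Product: 20 tert-butyl 3-{(2R)-4-(acetoxymethyl)-2-[(1Z)-2-methyl-5,6-dioxohept-1-en-1-yl]-5-oxo-2,5-dihydrofuran-3-yl}-3-oxopropanoate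
Conditions: PhI(O2CCF3)2, MeCN/H2O 9:1, 0 °C
Reagents that add atoms: water, O
Why: oxidative dethioketalisation, in which the iodane attacks sulfur far faster than the alkenes or the 1,3-dicarbonyl unit, releases the C1/C10 diketone under weakly acidic conditions.

Step 13
Reactants: 20 tert-butyl 3-{(2R)-4-(acetoxymethyl)-2-[(1Z)-2-methyl-5,6-dioxohept-1-en-1-yl]-5-oxo-2,5-dihydrofuran-3-yl}-3-oxopropanoate
Product: 22 (6R,10S)-13-acetoxy-10-hydroxy-1,8-dioxogermacra-4Z,7(11)-dien-12,6-olide, via keto acid 21 (not isolated)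
Conditions: CF3CO2H/CH2Cl2 1:3, 0 °C, evaporation; then slow addition to Cu(OTf)2 (20 mol %), (S,S)-2,2'-(propane-2,2-diyl)bis(4-tert-butyl-4,5-dihydrooxazole) (22 mol %), 2,6-lutidine (20 mol %), THF, 23 °C, final 2 mM
Reagents that add atoms: none
Why: Proposed new method: acidolysis frees the β-keto acid 21, whose copper-bound enol carboxylate adds through C9 to the C10 carbonyl of the C1/C10 diketone held as a five-membered chelate on the divalent copper–bis(oxazoline) centre, and the resulting β-hydroxy keto acid loses CO2 irreversibly, which pulls the otherwise reversible aldol closure of a medium ring forward and leaves C9 as CH2. The closest known reactions are the intermolecular bis(oxazoline)copper-catalysed additions of enolsilanes to pyruvates and 2,3-diketones and the intermolecular decarboxylative aldol additions of β-keto acids and malonic half thioesters to activated carbonyl compounds; the ring-closing version is new. The ten-membered carbocycle closes in a 10-exo-trig mode. The C10 stereocentre is set by the catalyst: in the square-planar chelate the tert-butyl groups of the (S,S)-ligand should leave the si face of C10 open, which corresponds to 10S, and the antipodal ligand is at hand should the tether override this preference. The step needs carbanion formation at C9 only, which the β-keto acid secures because it is by far the strongest carbon acid present (the butenolide C6–H and the diketone α-hydrogens are not engaged by lutidine), attack at C10 and not at C1, which the small methyl flank and the less favourable nine-membered alternative secure, and ring closure over oligomerisation, which slow addition to high dilution secures.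

Step 14
Reactants: 22 (6R,10S)-13-acetoxy-10-hydroxy-1,8-dioxogermacra-4Z,7(11)-dien-12,6-olide
Product: 23 (6R,8S,10S)-10,13-diacetoxy-8-hydroxy-1-oxogermacra-4Z,7(11)-dien-12,6-olide
Conditions: SmI2 (30 mol %) premixed with CH3CHO (10 equiv), THF, −10 °C; then 22
Reagents that add atoms: acetaldehyde, CC=O
Why: Proposed new method: acetaldehyde and the tertiary C10 hydroxyl form a hemiacetal that the trivalent samarium catalyst (formed from SmI2 and the aldehyde before the substrate is added, so that no divalent samarium meets the ene-dione) ties to the C8 carbonyl, and the hemiacetal hydrogen passes to C8 through a six-membered transition state on the ring face that carries O10, which should set 8S (trans to O10 across the ring) and turn the tertiary oxygen into its acetate, the C1 ketone lying one atom too close for such a transfer; the closest known reaction is the Evans–Tishchenko reduction of secondary β-hydroxy ketones, and the tertiary, acyl-flanked carbinol is the untested element.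

Step 15
Reactants: 23 (6R,8S,10S)-10,13-diacetoxy-8-hydroxy-1-oxogermacra-4Z,7(11)-dien-12,6-olide
Product: 24 CNP0115165.3, (6R,8S,10S)-10,13-diacetoxy-8-(methacryloyloxy)-1-oxogermacra-4Z,7(11)-dien-12,6-olide
Conditions: methacrylic anhydride, DMAP (cat.), pyridine, CH2Cl2, 0 °C
Reagents that add atoms: methacrylic anhydride, CC(=C)C(=O)OC(=O)C(C)=C
Why: DMAP-catalysed acylation of the only free hydroxyl under weakly basic conditions, the trans 1,3-relationship across the ring disfavouring acetyl migration from O10 to O8.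

Compound list
1 | but-2-yn-1-ol | CC#CCO | starting material
2 | (2Z)-3-iodobut-2-en-1-ol | C/C(I)=C/CO | intermediate
3 | (3-ethoxy-3-oxopropyl)zinc bromide | CCOC(=O)CC[Zn]Br | starting material
4 | ethyl (4Z)-6-hydroxy-4-methylhex-4-enoate | CCOC(=O)CC/C(C)=C\CO | intermediate
5 | 2-methyl-1,3-dithiane | CC1SCCCS1 | starting material
6 | 2-lithio-2-methyl-1,3-dithiane (not isolated) | [Li]C1(C)SCCCS1 | intermediate
7 | (4Z)-6-hydroxy-4-methyl-1-(2-methyl-1,3-dithian-2-yl)hex-4-en-1-one | CC1(SCCCS1)C(=O)CC/C(C)=C\CO | intermediate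
8 | (2Z)-3-methyl-6-(2-methyl-1,3-dithian-2-yl)-6-oxohex-2-enal | CC1(SCCCS1)C(=O)CC/C(C)=C\C=O | intermediate
9 | methyl propanoate | CCC(=O)OC | starting material
10 | di-tert-butyl oxalate | CC(C)(C)OC(=O)C(=O)OC(C)(C)C | starting material
11 | 1-tert-butyl 4-methyl 3-methyl-2-oxobutanedioate (racemic, enolisable) | COC(=O)C(C)C(=O)C(=O)OC(C)(C)C | intermediate
12 | 1-tert-butyl 4-methyl (2Z)-3-methyl-2-[(trifluoromethanesulfonyl)oxy]but-2-enedioate | CC(C)(C)OC(=O)/C(OS(=O)(=O)C(F)(F)F)=C(\C)C(=O)OC | intermediate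
13 | 1-tert-butyl 4-methyl (2E)-3-(bromomethyl)-2-[(trifluoromethanesulfonyl)oxy]but-2-enedioate | CC(C)(C)OC(=O)/C(OS(=O)(=O)C(F)(F)F)=C(\CBr)C(=O)OC | intermediate
14 | 1-tert-butyl 4-methyl (2Z)-3-(acetoxymethyl)-2-[(trifluoromethanesulfonyl)oxy]but-2-enedioate | CC(C)(C)OC(=O)/C(OS(=O)(=O)C(F)(F)F)=C(\COC(C)=O)C(=O)OC | intermediate
15 | 1-tert-butyl 4-methyl (2E)-3-(acetoxymethyl)-2-[(1R,2Z)-3-methyl-6-(2-methyl-1,3-dithian-2-yl)-6-oxo-1-(trimethylsilyloxy)hex-2-en-1-yl]but-2-enedioate (not isolated) | CC1(SCCCS1)C(=O)CC/C(C)=C\[C@@H](O[Si](C)(C)C)/C(C(=O)OC(C)(C)C)=C(/COC(C)=O)C(=O)OC | intermediate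
16 | tert-butyl (2R)-4-(acetoxymethyl)-2-[(1Z)-2-methyl-5-(2-methyl-1,3-dithian-2-yl)-5-oxopent-1-en-1-yl]-5-oxo-2,5-dihydrofuran-3-carboxylate | CC1(SCCCS1)C(=O)CC/C(C)=C\[C@H]1OC(=O)C(COC(C)=O)=C1C(=O)OC(C)(C)C | intermediate
17 | (2R)-4-(acetoxymethyl)-2-[(1Z)-2-methyl-5-(2-methyl-1,3-dithian-2-yl)-5-oxopent-1-en-1-yl]-5-oxo-2,5-dihydrofuran-3-carboxylic acid | CC1(SCCCS1)C(=O)CC/C(C)=C\[C@H]1OC(=O)C(COC(C)=O)=C1C(=O)O | intermediate
18 | 1-{(2R)-4-(acetoxymethyl)-2-[(1Z)-2-methyl-5-(2-methyl-1,3-dithian-2-yl)-5-oxopent-1-en-1-yl]-5-oxo-2,5-dihydrofuran-3-carbonyl}-1H-imidazole (not isolated) | CC1(SCCCS1)C(=O)CC/C(C)=C\[C@H]1OC(=O)C(COC(C)=O)=C1C(=O)n1ccnc1 | intermediate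
19 | tert-butyl 3-{(2R)-4-(acetoxymethyl)-2-[(1Z)-2-methyl-5-(2-methyl-1,3-dithian-2-yl)-5-oxopent-1-en-1-yl]-5-oxo-2,5-dihydrofuran-3-yl}-3-oxopropanoate | CC1(SCCCS1)C(=O)CC/C(C)=C\[C@H]1OC(=O)C(COC(C)=O)=C1C(=O)CC(=O)OC(C)(C)C | intermediate
20 | tert-butyl 3-{(2R)-4-(acetoxymethyl)-2-[(1Z)-2-methyl-5,6-dioxohept-1-en-1-yl]-5-oxo-2,5-dihydrofuran-3-yl}-3-oxopropanoate | CC(=O)C(=O)CC/C(C)=C\[C@H]1OC(=O)C(COC(C)=O)=C1C(=O)CC(=O)OC(C)(C)C | intermediate
21 | 3-{(2R)-4-(acetoxymethyl)-2-[(1Z)-2-methyl-5,6-dioxohept-1-en-1-yl]-5-oxo-2,5-dihydrofuran-3-yl}-3-oxopropanoic acid (not isolated) | CC(=O)C(=O)CC/C(C)=C\[C@H]1OC(=O)C(COC(C)=O)=C1C(=O)CC(=O)O | intermediate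
22 | (6R,10S)-13-acetoxy-10-hydroxy-1,8-dioxogermacra-4Z,7(11)-dien-12,6-olide | O=C1C[C@](C)(O)C(=O)CC/C(C)=C\[C@H]2OC(=O)C(COC(C)=O)=C12 | intermediate
23 | (6R,8S,10S)-10,13-diacetoxy-8-hydroxy-1-oxogermacra-4Z,7(11)-dien-12,6-olide | O[C@H]1C[C@](C)(OC(C)=O)C(=O)CC/C(C)=C\[C@H]2OC(=O)C(COC(C)=O)=C12 | intermediate
24 | CNP0115165.3, (6R,8S,10S)-10,13-diacetoxy-8-(methacryloyloxy)-1-oxogermacra-4Z,7(11)-dien-12,6-olide | C=C(C)C(=O)O[C@H]1C[C@](C)(OC(C)=O)C(=O)CC/C(C)=C\[C@H]2OC(=O)C(COC(C)=O)=C12 | target

Total step count: 15. Longest linear sequence: 11 steps (steps 1–4 and 9–15; the branch through steps 5–8 and 9–15 is equally long).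

Steps most likely to fail

Step 13. Loss of CO2 from 21 to the plain methyl ketone, or intermolecular aldol addition, may outrun closure of the ten-membered ring, and addition at C1 would give the nine-membered isomer. The fallback uses known reaction types and closes the ring at C6–C7 instead; it sets out from 14 and 8 and returns at 22. Acidolysis of 14 (CF3CO2H, CH2Cl2, 0 °C) would give the triflate acid F1. Its activation with 1,1'-carbonyldiimidazole would give the acyl imidazolide F2 (not isolated), and acylation of Mg(O2CCH2CO2tBu)2 would give the triflate β-keto ester F3. A second acidolysis would give the triflate β-keto acid F4. Treatment of 8 with PhI(O2CCF3)2 in aqueous MeCN would give the dioxo enal F5. An intermolecular decarboxylative aldol addition of F4 to the chelating diketone of F5 under the copper catalyst of step 13, a reaction class documented for β-keto acids and 1,2-dicarbonyl electrophiles and needing no dilution, would give the open-chain ketol F6 with C10 set by the ligand. An intramolecular Nozaki–Hiyama–Kishi coupling of the enol triflate and the aldehyde of F6 (CrCl2, catalytic NiCl2, chiral ligand, DMSO/THF, high dilution), a well-precedented way to close medium and large rings, would give the ring-closed hydroxy ester F7 (not isolated), with C6 set under the influence of the ligand and of C10, and its lactonisation on acidic work-up would give 22.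

Step 14. Hemiacetal formation at the hindered tertiary hydroxyl may be slow, so that Lewis-acid-induced retro-aldol opening of the ring or unselective reduction competes. The fallback sets out from 22 and returns at 23. Acetylation of the tertiary hydroxyl (Ac2O, Sc(OTf)3 cat., MeCN, −20 °C) would give the keto acetate F8. A Corey–Bakshi–Shibata reduction of the conjugated C8 ketone ((R)-2-methyl-CBS-oxazaborolidine, catecholborane, toluene, −78 °C; reagent control, the butenolide alkene taken as the large group) would then give 23.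

Step 9. Facial discrimination in the addition of the alkenylchromium species to the enal may be insufficient (low enantiomeric purity at C6), or oxidative addition of the hindered triflate may be slow. The fallback sets out from 8 and 14 and returns at 16. The coupling run with stoichiometric CrCl2 and catalytic NiCl2 in DMF without a chiral ligand, the most general form of the reaction, would give the racemic hydroxy diester F9 (not isolated) and, after lactonisation, the racemic butenolide F10. Its enantiomers would be separated by preparative chromatography on a chiral stationary phase to give 16.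

Further compounds
F1 | step 13 | (2Z)-3-(acetoxymethyl)-4-methoxy-4-oxo-2-[(trifluoromethanesulfonyl)oxy]but-2-enoic acid | OC(=O)/C(OS(=O)(=O)C(F)(F)F)=C(\COC(C)=O)C(=O)OC
F2 | step 13 | methyl (2Z)-2-(acetoxymethyl)-4-(1H-imidazol-1-yl)-4-oxo-3-[(trifluoromethanesulfonyl)oxy]but-2-enoate | O=C(n1ccnc1)/C(OS(=O)(=O)C(F)(F)F)=C(\COC(C)=O)C(=O)OC
F3 | step 13 | 6-tert-butyl 1-methyl (2Z)-2-(acetoxymethyl)-4-oxo-3-[(trifluoromethanesulfonyl)oxy]hex-2-enedioate | CC(C)(C)OC(=O)CC(=O)/C(OS(=O)(=O)C(F)(F)F)=C(\COC(C)=O)C(=O)OC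
F4 | step 13 | (4Z)-5-(acetoxymethyl)-6-methoxy-3,6-dioxo-4-[(trifluoromethanesulfonyl)oxy]hex-4-enoic acid | OC(=O)CC(=O)/C(OS(=O)(=O)C(F)(F)F)=C(\COC(C)=O)C(=O)OC
F5 | step 13 | (2Z)-3-methyl-6,7-dioxooct-2-enal | CC(=O)C(=O)CC/C(C)=C\C=O
F6 | step 13 | methyl (2Z,6S,10Z)-2-(acetoxymethyl)-6-hydroxy-6,10-dimethyl-4,7,12-trioxo-3-[(trifluoromethanesulfonyl)oxy]dodeca-2,10-dienoate | O=C/C=C(C)\CCC(=O)[C@@](C)(O)CC(=O)/C(OS(=O)(=O)C(F)(F)F)=C(\COC(C)=O)C(=O)OC
F7 | step 13 | ten-membered carbocycle of 22 before lactonisation: (6R,10S)-6,10-dihydroxy-1,8-dioxo ring with exocyclic C7=C11 bearing CH2OAc and CO2CH3, C6 cis to CO2CH3 | O=C1C[C@](C)(O)C(=O)CC/C(C)=C\[C@@H](O)/C1=C(/COC(C)=O)C(=O)OC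
F8 | step 14 | (6R,10S)-10,13-diacetoxy-1,8-dioxogermacra-4Z,7(11)-dien-12,6-olide | O=C1C[C@](C)(OC(C)=O)C(=O)CC/C(C)=C\[C@H]2OC(=O)C(COC(C)=O)=C12
F9 | step 9 | 1-tert-butyl 4-methyl (2E)-3-(acetoxymethyl)-2-[(1RS,2Z)-1-hydroxy-3-methyl-6-(2-methyl-1,3-dithian-2-yl)-6-oxohex-2-en-1-yl]but-2-enedioate | CC1(SCCCS1)C(=O)CC/C(C)=C\C(O)/C(C(=O)OC(C)(C)C)=C(/COC(C)=O)C(=O)OC
F10 | step 9 | tert-butyl (2RS)-4-(acetoxymethyl)-2-[(1Z)-2-methyl-5-(2-methyl-1,3-dithian-2-yl)-5-oxopent-1-en-1-yl]-5-oxo-2,5-dihydrofuran-3-carboxylate | CC1(SCCCS1)C(=O)CC/C(C)=C\C1OC(=O)C(COC(C)=O)=C1C(=O)OC(C)(C)C
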